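**Retrosynthetic overview**

- Oxane numbering used throughout: O1, C2 (carries the acrylic acid, α-carbon = Cα), C3, C4, C5 (carries the side chain C1', C2', …), C6 (the OCH2 carbon). The two ring substituents are cis, (2R,5R).
- Enabling feature: the carboxyl group is 1,3 to O1 (O1–C2–Cα–CO2H), so the carboxyl oxygen and O1 can both be tied to C6 as an acylal, a temporary 1,3-dioxan-4-one (ring A).
- Key disconnection C5–C6: the C6 acylal radical closes the oxane (ring B) 6-exo onto an allyl sulfone, giving a 2,9-dioxabicyclo[3.3.1]nonan-3-one. The bridge locks the C2 substituent axial, so the new C5 vinyl group goes equatorial, which is the cis-2,5 relation.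
- Ring order: ring A (step 4), then ring B (step 5), then ring A is cut open at C6 by silane reduction (step 7), which returns C6 to CH2 and frees the acid.
- Other disconnections: C2'–C3' by B-alkyl Suzuki coupling of the C5 vinyl group with an (E)-alkenyl iodide from geranyl bromide; exo-methylene by Eschenmoser methylenation; C2 by Noyori hydrogenation.

Key step: step 5

Assumption: methyl 3-oxohept-6-enoate (1) is taken as a purchasable β-keto ester, and the target is read as the cis-2,5-disubstituted oxane.

**Route**

Step 1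
Reactants: 1 methyl 3-oxohept-6-enoate
Product: 2 methyl (3R)-3-hydroxyhept-6-enoate
Conditions: H2 (4 atm), RuCl2[(R)-BINAP] (0.5 mol%), MeOH, 60 °C
Reagents that add atoms: none
Why: Noyori asymmetric hydrogenation, in which the chelated β-keto ester takes hydride on the carbonyl face fixed by the (R)-BINAP ligand and should give the (3R)-alcohol, the future C2, while the remote unactivated alkene is left alone at low pressure.

Step 2
Reactants: 2 methyl (3R)-3-hydroxyhept-6-enoate; 3 allyl phenyl sulfone
Product: 4 methyl (3R,6E)-8-(benzenesulfonyl)-3-hydroxyoct-6-enoate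
Conditions: second-generation Hoveyda–Grubbs catalyst (5 mol%), 3 (3 equiv), CH2Cl2, 40 °C
Reagents that add atoms: none
Why: Olefin cross-metathesis of the terminal alkene with excess allyl sulfone should give mainly the (E)-allyl sulfone with loss of ethene; the alkene geometry is irrelevant because step 5 turns this alkene into a vinyl group.

Step 3
Reactants: 4 methyl (3R,6E)-8-(benzenesulfonyl)-3-hydroxyoct-6-enoate
Product: 5 (3R,6E)-8-(benzenesulfonyl)-3-hydroxyoct-6-enoic acid
Conditions: LiOH, THF/H2O, 0 °C; then 1 M HCl
Reagents that add atoms: lithium hydroxide, [Li+].[OH-]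
Why: Saponification (BAc2) at 0 °C should cleave the methyl ester without dehydrating the β-hydroxy acid or isomerising the allyl sulfone, and the stereocentre is not touched.

Step 4
Reactants: 5 (3R,6E)-8-(benzenesulfonyl)-3-hydroxyoct-6-enoic acid; 6 glyoxylic acid monohydrate
Product: 7 (6R)-6-[(3E)-5-(benzenesulfonyl)pent-3-en-1-yl]-4-oxo-1,3-dioxane-2-carboxylic acid (mixture of C2 epimers)
Conditions: PPTS (10 mol%), 4 Å molecular sieves, MeCN/CH2Cl2, 25 → 40 °C
Reagents that add atoms: none
Why: Acid-catalysed acetalisation of a β-hydroxy acid with an aldehyde to a 1,3-dioxan-4-one, in which the hydroxyl adds to the glyoxylic aldehyde and the carboxyl closes the six-membered acylal with loss of water; the new acetal centre forms as a mixture, which is harmless because it becomes a radical in step 5.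

Step 5
Reactants: 7 (6R)-6-[(3E)-5-(benzenesulfonyl)pent-3-en-1-yl]-4-oxo-1,3-dioxane-2-carboxylic acid
Product: 8 (1R,5R,8S)-8-ethenyl-2,9-dioxabicyclo[3.3.1]nonan-3-one
Conditions: [Ir{dF(CF3)ppy}2(dtbbpy)]PF6 (2 mol%), K2HPO4 (1.2 equiv), DMF (0.01 M), blue LEDs (450 nm), 25 °C, Ar
Reagents that add atoms: none
Why: Proposed new method: the excited trivalent iridium photocatalyst oxidises the carboxylate of 7, CO2 is lost, and the nucleophilic acylal radical at C6 (a 4-oxo-1,3-dioxan-2-yl radical) adds to C5 of the allyl sulfone; the β-sulfonyl radical then expels PhSO2•, which divalent iridium reduces to sulfinate, so the cycle is redox-neutral and needs no hydrogen donor. The closest known reaction types are the photoredox decarboxylative allylation of α-oxy acids with allyl sulfones, the decarboxylative formation of dialkoxymethyl radicals from dialkoxyacetic acids and radical cyclisations of 1,3-dioxan-2-yl radicals onto tethered alkenes; their use on an acylal radical to close a bridged ring is the untested part. Ring B (the oxane) closes 6-exo-trig through a chair in which the radical bonds axially at C6, which is possible only when the C3–C5 chain on C2 is also axial on ring A, so the lactone bridge ends cis-diaxial on the new oxane and the acetal centre (C1 of 8, R) is dictated by the geometry of the bridge. The new centre at C5 (C8 of 8, S) is controlled by ring A: with the C2 substituent locked axial, the alkene takes the equatorial site of the chair, which places the vinyl group on the same face as the bridge, that is cis to the future acrylic acid. The step is stereoconvergent, because both C6 epimers of 7 give the same radical and both alkene isomers give the same vinyl group. It needs 6-exo attack to outrun 1,5-hydrogen transfer from the allylic C4–H, 7-endo attack and intermolecular addition; the polarity match of the electron-rich radical with the sulfone-bearing alkene, high dilution, the absence of a hydrogen donor and the saturated Cα (no competing acrylate acceptor) should secure this.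

Step 6
Reactants: 8 (1R,5R,8S)-8-ethenyl-2,9-dioxabicyclo[3.3.1]nonan-3-one
Product: 12 (1R,5R,8S)-8-ethenyl-4-methylidene-2,9-dioxabicyclo[3.3.1]nonan-3-one, via lithium enolate 9 (not isolated), via Mannich base 10 (not isolated), via trimethylammonium iodide 11 (not isolated)
Conditions: LiN(iPr)2, THF, −78 °C; Me2N=CH2 I (Eschenmoser's salt), −78 → −10 °C; then MeI, CH2Cl2, 25 °C; then DBU, 25 °C
Reagents that add atoms: Eschenmoser's salt (N,N-dimethylmethyleneiminium iodide), C=[N+](C)C.[I-]
Why: Eschenmoser methylenation, in which the lactone enolate (kept from β-elimination at −78 °C because the bridgehead C–O bond lies near the enolate plane) undergoes a Mannich reaction, and quaternisation followed by Hofmann-type elimination should give the exo-methylene lactone without touching a stereocentre.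

Step 7
Reactants: 12 (1R,5R,8S)-8-ethenyl-4-methylidene-2,9-dioxabicyclo[3.3.1]nonan-3-one
Product: 14 2-[(2R,5S)-5-ethenyloxan-2-yl]prop-2-enoic acid, via triethylsilyl ester 13 (not isolated)
Conditions: Et3SiH (5 equiv), TMSOTf (0.2 equiv), CH2Cl2, −78 → −20 °C; then aq. NaHCO3, then pH 3
Reagents that add atoms: none
Why: Ionic hydrogenation of the acylal, in which the Lewis acid ionises the C6–O(acyl) bond (carboxylate is the better leaving group) and Et3SiH reduces the oxane oxocarbenium ion at C6 to CH2, so ring A is removed, the acrylic acid is set free and C2 and C5 keep their cis relation.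

Step 8
Reactants: 15 1-(trimethylsilyl)propyne; 16 geranyl bromide
Product: 18 trimethyl[(5E)-6,10-dimethylundeca-5,9-dien-1-yn-1-yl]silane, via lithiated silylpropyne 17 (not isolated)
Conditions: n-BuLi, THF, −78 °C; then 16, −78 → 0 °C
Reagents that add atoms: none
Why: Propargylic alkylation, in which the lithiated silylpropyne reacts at its CH2 terminus in an SN2 displacement of the primary allylic bromide and so keeps the (E)-alkene of the geranyl unit.

Step 9
Reactants: 18 trimethyl[(5E)-6,10-dimethylundeca-5,9-dien-1-yn-1-yl]silane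
Product: 19 (5E)-6,10-dimethylundeca-5,9-dien-1-yne
Conditions: K2CO3 (0.2 equiv), MeOH, 25 °C
Reagents that add atoms: none
Why: Protodesilylation of the alkynylsilane by methoxide should free the terminal alkyne without touching the trisubstituted alkenes.

Step 10
Reactants: 19 (5E)-6,10-dimethylundeca-5,9-dien-1-yne
Product: 21 (1E,5E)-1-iodo-2,6,10-trimethylundeca-1,5,9-triene, via alkenyldimethylalane 20 (not isolated)
Conditions: Me3Al, Cp2ZrCl2 (0.25 equiv), CH2Cl2, 0 → 25 °C; then I2, THF, −30 °C
Reagents that add atoms: trimethylaluminium, C[Al](C)C; iodine, [I][I]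
Why: Negishi zirconium-catalysed carboalumination adds methyl and aluminium syn across the terminal alkyne (methyl to the internal carbon), and iodinolysis with retention should give the (E)-alkenyl iodide that fixes the geometry of the future C3'=C4' alkene.

Step 11
Reactants: 14 2-[(2R,5S)-5-ethenyloxan-2-yl]prop-2-enoic acid; 21 (1E,5E)-1-iodo-2,6,10-trimethylundeca-1,5,9-triene
Product: 23 rhopaloic acid B, 2-[(2R,5R)-5-[(3E,7E)-4,8,12-trimethyltrideca-3,7,11-trien-1-yl]oxan-2-yl]prop-2-enoic acid, via B-alkyl-9-BBN borane 22 (not isolated)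
Conditions: 9-BBN (2.5 equiv), THF, 0 → 25 °C; then 21, Pd(dppf)Cl2 (5 mol%), AsPh3 (10 mol%), Cs2CO3 (4 equiv), DMF/H2O, 25 °C; then pH 3
Reagents that add atoms: none
Why: B-alkyl Suzuki–Miyaura coupling, in which 9-BBN first turns the acid into its acyloxyborane and then hydroborates the vinyl group anti-Markovnikov in preference to the electron-poor 1,1-disubstituted acrylate, and the alkylborane couples with retention of the (E)-iodide geometry; the C5 descriptor changes from S to R only because the substituent priorities change.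

**Compound list**

1 | methyl 3-oxohept-6-enoate | COC(=O)CC(=O)CCC=C | starting material
2 | methyl (3R)-3-hydroxyhept-6-enoate | COC(=O)C[C@H](O)CCC=C | intermediate
3 | allyl phenyl sulfone, (prop-2-en-1-ylsulfonyl)benzene | C=CCS(=O)(=O)c1ccccc1 | starting material
4 | methyl (3R,6E)-8-(benzenesulfonyl)-3-hydroxyoct-6-enoate | COC(=O)C[C@H](O)CC/C=C/CS(=O)(=O)c1ccccc1 | intermediate
5 | (3R,6E)-8-(benzenesulfonyl)-3-hydroxyoct-6-enoic acid | OC(=O)C[C@H](O)CC/C=C/CS(=O)(=O)c1ccccc1 | intermediate
6 | glyoxylic acid monohydrate (2,2-dihydroxyacetic acid) | OC(O)C(=O)O | starting material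
7 | (6R)-6-[(3E)-5-(benzenesulfonyl)pent-3-en-1-yl]-4-oxo-1,3-dioxane-2-carboxylic acid, mixture of C2 epimers | OC(=O)C1OC(=O)C[C@@H](CC/C=C/CS(=O)(=O)c2ccccc2)O1 | intermediate
8 | (1R,5R,8S)-8-ethenyl-2,9-dioxabicyclo[3.3.1]nonan-3-one | O=C1C[C@H]2CC[C@@H](C=C)[C@@H](O1)O2 | intermediate
9 | lithium (1R,5R,8S)-8-ethenyl-2,9-dioxabicyclo[3.3.1]non-3-en-3-olate (lithium enolate of 8) | [Li+].[O-]C1=C[C@H]2CC[C@@H](C=C)[C@@H](O1)O2 | intermediate
10 | (1R,5R,8S)-4-[(dimethylamino)methyl]-8-ethenyl-2,9-dioxabicyclo[3.3.1]nonan-3-one (Mannich base, C4 epimers) | O=C1C(CN(C)C)[C@H]2CC[C@@H](C=C)[C@@H](O1)O2 | intermediate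
11 | [(1R,5R,8S)-8-ethenyl-3-oxo-2,9-dioxabicyclo[3.3.1]nonan-4-yl]-N,N,N-trimethylmethanaminium iodide | O=C1C(C[N+](C)(C)C)[C@H]2CC[C@@H](C=C)[C@@H](O1)O2.[I-] | intermediate
12 | (1R,5R,8S)-8-ethenyl-4-methylidene-2,9-dioxabicyclo[3.3.1]nonan-3-one | O=C1C(=C)[C@H]2CC[C@@H](C=C)[C@@H](O1)O2 | intermediate
13 | triethylsilyl 2-[(2R,5S)-5-ethenyloxan-2-yl]prop-2-enoate | C=C(C(=O)O[Si](CC)(CC)CC)[C@H]1CC[C@@H](C=C)CO1 | intermediate
14 | 2-[(2R,5S)-5-ethenyloxan-2-yl]prop-2-enoic acid (cis) | C=C(C(=O)O)[C@H]1CC[C@@H](C=C)CO1 | intermediate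
15 | 1-(trimethylsilyl)propyne | CC#C[Si](C)(C)C | starting material
16 | geranyl bromide, (2E)-1-bromo-3,7-dimethylocta-2,6-diene | BrC/C=C(\C)CCC=C(C)C | starting material
17 | 3-lithio-1-(trimethylsilyl)propyne | [Li]CC#C[Si](C)(C)C | intermediate
18 | trimethyl[(5E)-6,10-dimethylundeca-5,9-dien-1-yn-1-yl]silane | C[Si](C)(C)C#CCC/C=C(\C)CCC=C(C)C | intermediate
19 | (5E)-6,10-dimethylundeca-5,9-dien-1-yne | C#CCC/C=C(\C)CCC=C(C)C | intermediate
20 | dimethyl[(1E,5E)-2,6,10-trimethylundeca-1,5,9-trien-1-yl]alumane | C[Al](C)/C=C(\C)CC/C=C(\C)CCC=C(C)C | intermediate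
21 | (1E,5E)-1-iodo-2,6,10-trimethylundeca-1,5,9-triene | I/C=C(\C)CC/C=C(\C)CCC=C(C)C | intermediate
22 | 9-borabicyclo[3.3.1]nonan-9-yl 2-[(2R,5R)-5-[2-(9-borabicyclo[3.3.1]nonan-9-yl)ethyl]oxan-2-yl]prop-2-enoate | C=C(C(=O)OB1C2CCCC1CCC2)[C@H]1CC[C@@H](CCB2C3CCCC2CCC3)CO1 | intermediate
23 | rhopaloic acid B, 2-[(2R,5R)-5-[(3E,7E)-4,8,12-trimethyltrideca-3,7,11-trien-1-yl]oxan-2-yl]prop-2-enoic acid | C=C(C(=O)O)[C@H]1CC[C@@H](CC/C=C(\C)CC/C=C(\C)CCC=C(C)C)CO1 | target

**Step count and risks**

Total steps: 11. Longest linear sequence: 8 (steps 1–7 and 11).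

Step 5 (proposed new method). The 6-exo closure may be too slow, so that 1,5-hydrogen transfer from the allylic position takes over, or single-electron oxidation of the electron-poor carboxylate may be inefficient. The fallback replaces photoredox catalysis by a classical thiohydroxamate radical chain, which is known chemistry. It sets out from 7: esterification with 1-hydroxypyridine-2(1H)-thione and DCC gives the O-acyl thiohydroxamate (Barton ester) F1. Visible-light photolysis of F1 in dilute refluxing benzene starts a Barton decarboxylation chain in which the expelled phenylsulfonyl radical attacks the thiocarbonyl sulfur of the next molecule. The acylal radical cyclises onto the allyl sulfone and fragments as before, and the route is rejoined at 8.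

Step 4. Glyoxylic acid may esterify or oligomerise faster than the six-membered acylal closes, and the acylal acid may hydrolyse during work-up. The fallback uses a kinetic silyl-transfer acetalisation instead of an equilibrium condensation. It sets out from 5: persilylation with N,O-bis(trimethylsilyl)acetamide gives trimethylsilyl (3R,6E)-8-(benzenesulfonyl)-3-(trimethylsilyloxy)oct-6-enoate F2. Acetalisation of F2 with tert-butyl glyoxylate and catalytic TMSOTf at −78 °C gives tert-butyl (6R)-6-[(3E)-5-(benzenesulfonyl)pent-3-en-1-yl]-4-oxo-1,3-dioxane-2-carboxylate F3. TFA in CH2Cl2 then removes the tert-butyl group and the route is rejoined at 7.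

Step 11. The free acrylic acid may consume or be reduced by the borane, and the carboxylate may slow transmetalation so that protodeboronation wins. The fallback is a protecting-group detour. It sets out from 14: trimethylsilyldiazomethane in MeOH/toluene gives methyl 2-[(2R,5S)-5-ethenyloxan-2-yl]prop-2-enoate F4. Hydroboration with 9-BBN gives methyl 2-[(2R,5R)-5-[2-(9-borabicyclo[3.3.1]nonan-9-yl)ethyl]oxan-2-yl]prop-2-enoate F5, which is coupled with 21 under the same palladium conditions to methyl rhopaloate B F6. Saponification with LiOH in THF/H2O (Cα carries no hydrogen, so the ring oxygen cannot be eliminated) then arrives at 23.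

**Further compounds**

F1 | step 5 | 2-sulfanylidenepyridin-1(2H)-yl (6R)-6-[(3E)-5-(benzenesulfonyl)pent-3-en-1-yl]-4-oxo-1,3-dioxane-2-carboxylate | S=c1ccccn1OC(=O)C1OC(=O)C[C@@H](CC/C=C/CS(=O)(=O)c2ccccc2)O1
F2 | step 4 | trimethylsilyl (3R,6E)-8-(benzenesulfonyl)-3-(trimethylsilyloxy)oct-6-enoate | C[Si](C)(C)OC(=O)C[C@H](O[Si](C)(C)C)CC/C=C/CS(=O)(=O)c1ccccc1
F3 | step 4 | tert-butyl (6R)-6-[(3E)-5-(benzenesulfonyl)pent-3-en-1-yl]-4-oxo-1,3-dioxane-2-carboxylate | CC(C)(C)OC(=O)C1OC(=O)C[C@@H](CC/C=C/CS(=O)(=O)c2ccccc2)O1
F4 | step 11 | methyl 2-[(2R,5S)-5-ethenyloxan-2-yl]prop-2-enoate | C=C(C(=O)OC)[C@H]1CC[C@@H](C=C)CO1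
F5 | step 11 | methyl 2-[(2R,5R)-5-[2-(9-borabicyclo[3.3.1]nonan-9-yl)ethyl]oxan-2-yl]prop-2-enoate | C=C(C(=O)OC)[C@H]1CC[C@@H](CCB2C3CCCC2CCC3)CO1
F6 | step 11 | methyl 2-[(2R,5R)-5-[(3E,7E)-4,8,12-trimethyltrideca-3,7,11-trien-1-yl]oxan-2-yl]prop-2-enoate | C=C(C(=O)OC)[C@H]1CC[C@@H](CC/C=C(\C)CC/C=C(\C)CCC=C(C)C)CO1
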